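## Analysis of the target

Numbering used below: the chromenone part is numbered as a flavonol (O1, C2–C4, C4a, C5–C8, C8a, O7 on C7); the other part is numbered as a benzofuran-3(2H)-one (O1, C2, C3); "the hemiketal carbon" is the carbon that carries OH and a 4-hydroxyphenyl group (C8' of the systematic spiro name).

- The target 23 is a 4,6-dihydroxybenzofuran-3(2H)-one whose C2 is the spiro atom of a second five-membered ring. That ring is closed by C8 and C7–O7 of a 3,5,7,4'-oxygenated flavonol and by a hemiketal carbon bearing the second 4-hydroxyphenyl group.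
- There are two adjacent stereocentres. The spiro carbon (2S) is fully substituted: O1, the C3 ketone, flavonol C8 and the hemiketal carbon. At the hemiketal carbon (8'R) the hydroxyl lies on the face of the C3 carbonyl and the aryl group on the face of O1.
- The hemiketal is the ring tautomer of a 7-hydroxy ketone. Its configuration can equilibrate and follows the spiro centre, so only the spiro centre must be set by the synthesis.
- In the open form the spiro carbon is the central carbon of a non-enolizable 1,3-diketone, which nucleophilic bases cleave by retro-Claisen reaction. In the closed form a hemiketal alkoxide can fragment to an aryl ester and a planar benzofuranone enolate, so strong base endangers the spiro configuration.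
- The seven free hydroxyls and the electron-rich rings call for a mild last step.
- The hard part is the bond from the spiro carbon to flavonol C8. It joins a quaternary carbon to an arene position flanked by two oxygen-bearing carbons, and on an intact flavonol C8 is poorly distinguished from C6.
- The strategy rests on the flavonol benzo ring being a phloroglucinol ring, that is, a folded polyketide. C8 carries the spiro carbon and C7 carries the oxygen that closes the hemiketal. C8 can therefore begin as an sp3 methylene already bonded to C2, and C7 as an ester carbonyl.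

## Retrosynthetic reasoning

**23 ⇒ 22.** Only protecting groups are removed last. Five benzyl ethers (benzofuranone O4 and O6, flavonol O3, both aryl para-oxygens) go by hydrogenolysis under neutral conditions. The 5-hydroxyl and the hemiketal hydroxyl are already free in 22 because the key step creates them. No skeletal bond is made after the key step.

**22 ⇒ 21 ⇒ 20 (key disconnection).** Opening the O7–C bond of the hemiketal gives the hydroxy ketone 21. Cutting C7–C8 of its benzo ring and returning C5 and C7 to the carbonyl level gives 20. In 20, C8 is the methylene that links a 4-pyranone to C2, C7 is an ester carbonyl and C5 a ketone. The cut is made here because a ring built around C8 has no C6/C8 question, and the crowded aryl–quaternary bond becomes an alkyl–quaternary bond that can be made by substitution. The forward reaction must generate the C8 carbanion, make it attack the ester, and aromatize. The new O7 then sits ortho to C8 and next to the aroyl ketone, and closes the hemiketal without further help.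

**20 ⇒ 17 + 18, and 17 ⇒ 16.** The keto ester chain is cut between the ring acyl carbon and its methylene, giving acid 17 and malonate half ester 18. The chain is added late because its acidic methylene would compete in the alkylation and would cyclize onto a bromomethyl group. Acid 17 comes from allyl ester 16, which can be cleaved under neutral conditions. A hydrolysis with nucleophilic base is excluded by the 1,3-diketone at C2.

**16 ⇒ 5 + 15.** The C2–CH2 bond is cut to the stabilized anion of 5 and the primary bromide 15. This is the only step that has to set absolute configuration. The electrophile is an unhindered, vinylogously activated CH2Br, so the quaternary centre forms by SN2 reaction within a chiral ion pair.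

**5 ⇒ 2 + 3, and 2 ⇒ 1.** The benzofuranone ring is cut at O1–C2 and C3–C3a: phenol 2 is O-alkylated by bromo ketone 3, and the ketone enolate closes onto the benzoate ester. The aroyl group that later becomes the hemiketal carbon is in place from the start. Compound 2 comes from triol 1 by benzylation of the two hydroxyls that are not needed for ring closure.

**15 ⇒ 14 ⇒ 11 + 12; 11 ⇒ 8 + 9; 8 ⇒ 6 + 7.**
- The bromide is made directly from silyl ether 14, because a free hydroxymethyl group next to the ester would lactonize.
- The pyranone is cut at O1–C2 and C2–C3 (flavonol numbering of the later ring): acid chloride 12 acylates the only ketone α-carbon of enaminone 11, and the resulting enol oxygen displaces the amine.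
- Enaminone 11 is the C-acylation product of the amine adduct of ynoate 8 with acid chloride 9. Fixing one acyl group as an enamine makes the two oxygenated methylene groups different, so regiochemistry follows from the order of events.
- Ynoate 8 is the acylation product of alkyne 6 with chloroformate 7. The carbonyl carbon of 7 becomes flavonol C5.

## Alternatives that were turned down

**Alternative 1:**
- Disconnection: the spiro carbon is treated as the central carbon of a malonate, and the bond from flavonol O7 to the future hemiketal carbon is cut.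
- Forward key step: prochiral di-tert-butyl malonate A1 carries the 3,5-bis(benzyloxy)phenoxy group and the 7-hydroxyflavonol-8-yl group on one carbon. A chiral BINOL-derived phosphoric acid would make the 7-OH attack one of the two enantiotopic esters, giving lactone A2.
- For it: acid-catalysed desymmetrizing lactonization of hydroxy di-tert-butyl malonates is an established route to quaternary lactone centres, and the centre of A2 has no racemization pathway. On enantiocontrol alone this precedent is at least as strong as the ion-pair alkylation chosen here.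
- Against it:
  - A1 already contains the fully substituted carbon bonded to flavonol C8, so the hardest bond of the target must be made before the key step, and the key step does not help with it.
  - The nucleophile is a phenol and the product an aryl lactone. This is an activated ester, less favoured than the aliphatic lactones of the precedent.
  - After A2, an aryl nucleophile must add exactly once to the lactone, and the remaining ester must be turned into the C3 ketone by acylation of the phenoxy ring. Both have to be done in the presence of the flavonol carbonyl.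
- Comparison: the chosen route makes the C8–C2 bond by an unhindered substitution, closes two rings in the key step, and leaves one deprotection. Its enantioselective step has weaker precedent, and this is accepted in exchange.

**Alternative 2:**
- Disconnection: the benzo ring of the benzofuranone is taken apart into four bonds.
- Forward key step: spiro 5-(diazoacetyl)furan-3(2H)-one A3 is irradiated with benzyl ethynyl ether A4. Wolff shift, ketene–alkyne (2+2) addition, four-electron opening and six-electron closure would give A5, which has a free 4-OH and a methyl ketal.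
- For it: the mechanism fixes the resorcinol oxygen pattern, four C–C bonds form in one operation, and the benzannulation type is well established for alkoxyalkynes. On regiochemical certainty of its ring it is stronger than any step of the chosen route.
- Against it:
  - The ring it builds is the one that can be bought as a phloroglucinol derivative.
  - The spiro centre, the flavonol and the ketal must all be present in A3, so the difficult C8–C2 bond and the stereocentre are pushed onto a furan-3(2H)-one scaffold, for which no reliable asymmetric route is evident.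
  - The flavonol chromophore absorbs strongly where the diazo ketone must be photolysed, and 3-alkoxyflavones are photoreactive themselves.
  - The methyl ketal needs an extra acidic hydrolysis at the end.
- Comparison: the chosen route spends its de novo arene construction on the ring whose substitution is hard to reach, and needs fewer steps after the key event.

**Alternative 3:**
- Disconnection: the bond from the spiro carbon to the hemiketal carbon.
- Forward key step: racemic 2-(flavonol-8-yl)benzofuran-3(2H)-one A6 carries a 4-benzyloxybenzoate on O7. A mild inorganic base and a cinchona-derived ammonium salt would deprotonate C2, and the enolate would attack the ester carbonyl in a 5-exo-trig closure to give hexabenzyl ether A7.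
- For it: it is enantioconvergent, it forms the quaternary centre and the hemiketal ring together, and A7, like 22, is one hydrogenolysis from the target. On paper it is the shortest of all four strategies and in step count it is stronger than the chosen one.
- Against it:
  - A6 needs a C8-selective C–C bond to an intact 5,7-dioxygenated flavonol, where C6 competes.
  - The acyl transfer is the reverse of the fragmentation that a hemiketal alkoxide of this skeleton can undergo, so the stereocentre is created under conditions in which its formation may be reversible.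
  - The two faces of the enolate differ only by rotation about the C2–C8 bond while the electrophile is tethered to that aryl group. This gives the catalyst a weak handle.
- Comparison: the chosen route sets the centre in an irreversible intermolecular alkylation and removes the C6/C8 question altogether. It pays with a longer preparation of the pyranone partner.

Key step: step 10

Assumptions:
- The hemiketal carbon equilibrates through the open hydroxy ketone. The (8'R) epimer of the target (hydroxyl on the face of the C3 carbonyl) is taken to be the thermodynamically preferred one.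
- Bromo ketone 3 is taken to be purchasable.

## Route

**Step 1**
Reactants: 1 methyl 2,4,6-trihydroxybenzoate
Product: 2 methyl 2,4-bis(benzyloxy)-6-hydroxybenzoate
Conditions: BnBr (2.05 equiv), K2CO3, DMF, rt
Reagents that add atoms: benzyl bromide, BrCc1ccccc1
Why: Williamson etherification; with two equivalents, the para hydroxyl and one ortho hydroxyl react, while the remaining ortho hydroxyl is held back by its hydrogen bond to the ester carbonyl.

**Step 2**
Reactants: 2 methyl 2,4-bis(benzyloxy)-6-hydroxybenzoate; 3 2-bromo-1-[4-(benzyloxy)phenyl]ethan-1-one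
Product: 5 [4-(benzyloxy)phenyl][4,6-bis(benzyloxy)-3-hydroxy-1-benzofuran-2-yl]methanone (enol form of the 2-aroylbenzofuran-3(2H)-one), via aryl phenacyl ether 4 (not isolated)
Conditions: K2CO3, DMF, 50 °C; then KOt-Bu, THF, 0 °C → rt; aq. HCl
Reagents that add atoms: none
Why: O-alkylation of the phenol by the α-bromo ketone, then Dieckmann-type closure of the ketone enolate onto the benzoate ester (5-exo-trig); the stable enolate of the product drives the condensation.

**Step 3**
Reactants: 6 tert-butyldimethyl(prop-2-yn-1-yloxy)silane; 7 prop-2-en-1-yl carbonochloridate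
Product: 8 prop-2-en-1-yl 4-[(tert-butyldimethylsilyl)oxy]but-2-ynoate
Conditions: n-BuLi, THF, −78 °C; then 7, −78 → 0 °C
Reagents that add atoms: none
Why: Acylation of a lithium acetylide by a chloroformate, the standard route to ynoates.

**Step 4**
Reactants: 8 prop-2-en-1-yl 4-[(tert-butyldimethylsilyl)oxy]but-2-ynoate; 9 (benzyloxy)acetyl chloride
Product: 11 prop-2-en-1-yl 2-[(benzyloxy)acetyl]-4-[(tert-butyldimethylsilyl)oxy]-3-(pyrrolidin-1-yl)but-2-enoate, via enamino ester 10 (not isolated)
Conditions: pyrrolidine (1.0 equiv), CH2Cl2, 0 °C → rt; then pyridine, 9, 0 °C → rt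
Reagents that add atoms: pyrrolidine, C1CCNC1
Why: Conjugate addition of a secondary amine to the ynoate forms the enamino ester without a by-product, and its nucleophilic α-carbon is then C-acylated by the acid chloride (enamine acylation). A secondary amine is used so that the later ring closure can only give a pyranone and not a pyridone.

**Step 5**
Reactants: 11 prop-2-en-1-yl 2-[(benzyloxy)acetyl]-4-[(tert-butyldimethylsilyl)oxy]-3-(pyrrolidin-1-yl)but-2-enoate; 12 4-(benzyloxy)benzoyl chloride
Product: 14 prop-2-en-1-yl 5-(benzyloxy)-6-[4-(benzyloxy)phenyl]-2-{[(tert-butyldimethylsilyl)oxy]methyl}-4-oxo-4H-pyran-3-carboxylate, via enaminone diketone 13 (not isolated)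
Conditions: LiN(SiMe3)2 (2.2 equiv), THF, −78 °C; 12, −78 → 0 °C; then AcOH, rt
Reagents that add atoms: none
Why: The only ketone α-hydrogens of 11 are on the benzyloxymethyl carbon, so the lithium enolate forms there and is C-acylated by 12, the second equivalent of base taking up the more acidic diketone 13. On acidification the enol oxygen of 13 adds to the enamine carbon and expels the amine, which is the established enaminone route to 4-pyranones. Mild acid is used so that the silyl ether survives, since a free hydroxymethyl group next to the ester would lactonize.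

**Step 6**
Reactants: 14 prop-2-en-1-yl 5-(benzyloxy)-6-[4-(benzyloxy)phenyl]-2-{[(tert-butyldimethylsilyl)oxy]methyl}-4-oxo-4H-pyran-3-carboxylate
Product: 15 prop-2-en-1-yl 5-(benzyloxy)-6-[4-(benzyloxy)phenyl]-2-(bromomethyl)-4-oxo-4H-pyran-3-carboxylate
Conditions: Ph3PBr2, CH2Cl2, 0 °C → rt
Reagents that add atoms: dibromotriphenylphosphorane, BrP(Br)(c1ccccc1)(c1ccccc1)c1ccccc1
Why: Ph3PBr2 converts primary tert-butyldimethylsilyl ethers directly into bromides (oxyphosphonium formation with loss of the silyl bromide, then SN2 by bromide). The hydroxymethyl compound, which would close a five-membered lactone onto the neighbouring ester, is therefore never set free.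

**Step 7**
Reactants: 5 [4-(benzyloxy)phenyl][4,6-bis(benzyloxy)-3-hydroxy-1-benzofuran-2-yl]methanone; 15 prop-2-en-1-yl 5-(benzyloxy)-6-[4-(benzyloxy)phenyl]-2-(bromomethyl)-4-oxo-4H-pyran-3-carboxylate
Product: 16 prop-2-en-1-yl 5-(benzyloxy)-6-[4-(benzyloxy)phenyl]-2-({(2R)-4,6-bis(benzyloxy)-2-[4-(benzyloxy)benzoyl]-3-oxo-2,3-dihydro-1-benzofuran-2-yl}methyl)-4-oxo-4H-pyran-3-carboxylate
Conditions: O-allyl-N-(9-anthracenylmethyl)cinchonidinium bromide (10 mol %), K2CO3 (powdered), toluene, −20 °C
Reagents that add atoms: none
Why: Enantioselective phase-transfer alkylation of the cyclic β-dicarbonyl anion of 5 as a chiral ammonium ion pair; the soft, vinylogously activated primary bromide, the nonpolar solvent and the ammonium counter-ion favour C- over O-alkylation, and the catalyst shields one face of the planar 3-oxidobenzofuran so that C2 forms as (R). The sense of induction has to be confirmed on this enolate, and the pseudoenantiomeric cinchoninium salt would be used if the other face reacts.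

**Step 8**
Reactants: 16 prop-2-en-1-yl 5-(benzyloxy)-6-[4-(benzyloxy)phenyl]-2-({(2R)-4,6-bis(benzyloxy)-2-[4-(benzyloxy)benzoyl]-3-oxo-2,3-dihydro-1-benzofuran-2-yl}methyl)-4-oxo-4H-pyran-3-carboxylate
Product: 17 5-(benzyloxy)-6-[4-(benzyloxy)phenyl]-2-({(2R)-4,6-bis(benzyloxy)-2-[4-(benzyloxy)benzoyl]-3-oxo-2,3-dihydro-1-benzofuran-2-yl}methyl)-4-oxo-4H-pyran-3-carboxylic acid
Conditions: Pd(PPh3)4 (5 mol %), N-methylaniline, THF, rt
Reagents that add atoms: none
Why: Allyl ester cleavage through a π-allyl complex of zerovalent palladium with a weakly nucleophilic amine as allyl acceptor; the conditions are neutral, so the base-labile 1,3-diketone at C2 and the benzyl ethers are left alone.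

**Step 9**
Reactants: 17 5-(benzyloxy)-6-[4-(benzyloxy)phenyl]-2-({(2R)-4,6-bis(benzyloxy)-2-[4-(benzyloxy)benzoyl]-3-oxo-2,3-dihydro-1-benzofuran-2-yl}methyl)-4-oxo-4H-pyran-3-carboxylic acid; 18 potassium 3-methoxy-3-oxopropanoate
Product: 20 methyl 3-[5-(benzyloxy)-6-[4-(benzyloxy)phenyl]-2-({(2R)-4,6-bis(benzyloxy)-2-[4-(benzyloxy)benzoyl]-3-oxo-2,3-dihydro-1-benzofuran-2-yl}methyl)-4-oxo-4H-pyran-3-yl]-3-oxopropanoate, via acyl imidazolide 19 (not isolated)
Conditions: 1,1'-carbonyldiimidazole, THF, rt; then 18, MgCl2, Et3N, MeCN, rt → 40 °C; aq. HCl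
Reagents that add atoms: 1,1'-carbonyldiimidazole, O=C(n1ccnc1)n1ccnc1 (its imidazolyl group is carried by intermediate 19 only)
Why: Decarboxylative Claisen condensation of an acyl imidazolide with a magnesium malonate half ester (Masamune–Brooks reaction); the nucleophile is soft and weakly basic, so neither the 1,3-diketone nor the pyranone methylene is attacked.

**Step 10**
Reactants: 20 methyl 3-[5-(benzyloxy)-6-[4-(benzyloxy)phenyl]-2-({(2R)-4,6-bis(benzyloxy)-2-[4-(benzyloxy)benzoyl]-3-oxo-2,3-dihydro-1-benzofuran-2-yl}methyl)-4-oxo-4H-pyran-3-yl]-3-oxopropanoate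
Product: 22 (2S,8'R)-3',4,6-tris(benzyloxy)-2',8'-bis[4-(benzyloxy)phenyl]-5',8'-dihydroxy-3H,4'H,8'H-spiro[[1]benzofuran-2,9'-furo[2,3-h]chromene]-3,4'-dione, via open hydroxy ketone 21 (not isolated)
Conditions: LiN(SiMe3)2 (3.5 equiv), THF, −78 → 0 °C; AcOH quench
Reagents that add atoms: none
Why: Proposed new method: the first equivalent of LiN(SiMe3)2 forms the chelated keto ester enolate and a second removes a proton from the pyranone 6-methylene (flavonol C8), which is vinylogous to the pyranone carbonyl; this carbanion attacks the ester carbonyl, the alkoxide leaves, and two enolizations give the aromatic 5,7-dihydroxy ring of 21, whose O7 phenoxide adds to the neighbouring aroyl ketone to give 22. The closest known reaction types are the base-induced Claisen cycloaromatization of 3,5-diketo esters to phloroglucinols and the acylation of laterally deprotonated 2-alkyl-4-pyranones by esters; their intramolecular combination on a pyranone to give a chromone benzo ring has not been demonstrated. The benzo ring closes in a 6-exo-trig (enolendo) mode and forms C7–C8; the hemiketal ring closes in a 5-exo-trig mode and forms the O7–C bond. The spiro centre has no hydrogen and none of its bonds is broken on the intended path, so its arrangement is carried over unchanged; the descriptor changes from (R) to (2S) only because the CIP priorities change. The new hemiketal centre is reversible and is set by the spiro centre under thermodynamic control, the hydroxyl settling on the face of the C3 carbonyl (hydrogen bond) and the aryl group on the face of O1. The step needs C-acylation at the ester in preference to reaction at the two ketones on C2 and to loss of the benzofuranone aryloxide from the carbanion. Only the ester can be reached through a six-membered transition state (the ketones could only close three-membered rings), a non-nucleophilic amide base leaves the 1,3-diketone alone, and low temperature is meant to hold back β-elimination until aromatization removes the acidic C8 hydrogen for good.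

**Step 11**
Reactants: 22 (2S,8'R)-3',4,6-tris(benzyloxy)-2',8'-bis[4-(benzyloxy)phenyl]-5',8'-dihydroxy-3H,4'H,8'H-spiro[[1]benzofuran-2,9'-furo[2,3-h]chromene]-3,4'-dione
Product: 23 (2S,8'R)-3',4,5',6,8'-pentahydroxy-2',8'-bis(4-hydroxyphenyl)-3H,4'H,8'H-spiro[[1]benzofuran-2,9'-furo[2,3-h]chromene]-3,4'-dione (target, CNP0283000.1)
Conditions: H2 (1 atm), 10% Pd/C, EtOAc/THF, rt
Reagents that add atoms: none
Why: Hydrogenolysis of five aryl benzyl ethers under neutral conditions; no alcohol solvent is used, so the hemiketal is not exchanged to a ketal, and the tetrasubstituted flavonol double bond and the aryl ketone are expected to survive mild conditions.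

## Compound list

1 | methyl 2,4,6-trihydroxybenzoate | COC(=O)c1c(O)cc(O)cc1O | starting material
2 | methyl 2,4-bis(benzyloxy)-6-hydroxybenzoate | COC(=O)c1c(O)cc(OCc2ccccc2)cc1OCc1ccccc1 | intermediate
3 | 2-bromo-1-[4-(benzyloxy)phenyl]ethan-1-one | O=C(CBr)c1ccc(OCc2ccccc2)cc1 | starting material
4 | methyl 2,4-bis(benzyloxy)-6-{2-[4-(benzyloxy)phenyl]-2-oxoethoxy}benzoate | COC(=O)c1c(OCC(=O)c2ccc(OCc3ccccc3)cc2)cc(OCc2ccccc2)cc1OCc1ccccc1 | intermediate (not isolated)
5 | [4-(benzyloxy)phenyl][4,6-bis(benzyloxy)-3-hydroxy-1-benzofuran-2-yl]methanone (enol form of 2-[4-(benzyloxy)benzoyl]-4,6-bis(benzyloxy)-1-benzofuran-3(2H)-one) | O=C(c1ccc(OCc2ccccc2)cc1)c1oc2cc(OCc3ccccc3)cc(OCc3ccccc3)c2c1O | intermediate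
6 | tert-butyldimethyl(prop-2-yn-1-yloxy)silane | C#CCO[Si](C)(C)C(C)(C)C | starting material
7 | prop-2-en-1-yl carbonochloridate (allyl chloroformate) | C=CCOC(=O)Cl | starting material
8 | prop-2-en-1-yl 4-[(tert-butyldimethylsilyl)oxy]but-2-ynoate | C=CCOC(=O)C#CCO[Si](C)(C)C(C)(C)C | intermediate
9 | (benzyloxy)acetyl chloride | O=C(Cl)COCc1ccccc1 | starting material
10 | prop-2-en-1-yl (2E)-4-[(tert-butyldimethylsilyl)oxy]-3-(pyrrolidin-1-yl)but-2-enoate | C=CCOC(=O)/C=C(\CO[Si](C)(C)C(C)(C)C)N1CCCC1 | intermediate (not isolated)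
11 | prop-2-en-1-yl 2-[(benzyloxy)acetyl]-4-[(tert-butyldimethylsilyl)oxy]-3-(pyrrolidin-1-yl)but-2-enoate (push–pull alkene, geometry not fixed) | C=CCOC(=O)C(C(=O)COCc1ccccc1)=C(CO[Si](C)(C)C(C)(C)C)N1CCCC1 | intermediate
12 | 4-(benzyloxy)benzoyl chloride | O=C(Cl)c1ccc(OCc2ccccc2)cc1 | starting material
13 | prop-2-en-1-yl 2-{2-(benzyloxy)-3-[4-(benzyloxy)phenyl]-3-oxopropanoyl}-4-[(tert-butyldimethylsilyl)oxy]-3-(pyrrolidin-1-yl)but-2-enoate (enolizable, no defined stereochemistry) | C=CCOC(=O)C(C(=O)C(OCc1ccccc1)C(=O)c1ccc(OCc2ccccc2)cc1)=C(CO[Si](C)(C)C(C)(C)C)N1CCCC1 | intermediate (not isolated)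
14 | prop-2-en-1-yl 5-(benzyloxy)-6-[4-(benzyloxy)phenyl]-2-{[(tert-butyldimethylsilyl)oxy]methyl}-4-oxo-4H-pyran-3-carboxylate | C=CCOC(=O)c1c(CO[Si](C)(C)C(C)(C)C)oc(-c2ccc(OCc3ccccc3)cc2)c(OCc2ccccc2)c1=O | intermediate
15 | prop-2-en-1-yl 5-(benzyloxy)-6-[4-(benzyloxy)phenyl]-2-(bromomethyl)-4-oxo-4H-pyran-3-carboxylate | C=CCOC(=O)c1c(CBr)oc(-c2ccc(OCc3ccccc3)cc2)c(OCc2ccccc2)c1=O | intermediate
16 | prop-2-en-1-yl 5-(benzyloxy)-6-[4-(benzyloxy)phenyl]-2-({(2R)-4,6-bis(benzyloxy)-2-[4-(benzyloxy)benzoyl]-3-oxo-2,3-dihydro-1-benzofuran-2-yl}methyl)-4-oxo-4H-pyran-3-carboxylate | O=C1c2c(OCc3ccccc3)cc(OCc3ccccc3)cc2O[C@@]1(C(=O)c1ccc(OCc2ccccc2)cc1)Cc1oc(-c2ccc(OCc3ccccc3)cc2)c(OCc2ccccc2)c(=O)c1C(=O)OCC=C | intermediate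
17 | 5-(benzyloxy)-6-[4-(benzyloxy)phenyl]-2-({(2R)-4,6-bis(benzyloxy)-2-[4-(benzyloxy)benzoyl]-3-oxo-2,3-dihydro-1-benzofuran-2-yl}methyl)-4-oxo-4H-pyran-3-carboxylic acid | O=C1c2c(OCc3ccccc3)cc(OCc3ccccc3)cc2O[C@@]1(C(=O)c1ccc(OCc2ccccc2)cc1)Cc1oc(-c2ccc(OCc3ccccc3)cc2)c(OCc2ccccc2)c(=O)c1C(=O)O | intermediate
18 | potassium 3-methoxy-3-oxopropanoate (potassium methyl malonate) | COC(=O)CC(=O)[O-].[K+] | starting material
19 | (2R)-4,6-bis(benzyloxy)-2-[4-(benzyloxy)benzoyl]-2-({5-(benzyloxy)-6-[4-(benzyloxy)phenyl]-3-(1H-imidazole-1-carbonyl)-4-oxo-4H-pyran-2-yl}methyl)-1-benzofuran-3(2H)-one | O=C1c2c(OCc3ccccc3)cc(OCc3ccccc3)cc2O[C@@]1(C(=O)c1ccc(OCc2ccccc2)cc1)Cc1oc(-c2ccc(OCc3ccccc3)cc2)c(OCc2ccccc2)c(=O)c1C(=O)n1ccnc1 | intermediate (not isolated)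
20 | methyl 3-[5-(benzyloxy)-6-[4-(benzyloxy)phenyl]-2-({(2R)-4,6-bis(benzyloxy)-2-[4-(benzyloxy)benzoyl]-3-oxo-2,3-dihydro-1-benzofuran-2-yl}methyl)-4-oxo-4H-pyran-3-yl]-3-oxopropanoate | O=C1c2c(OCc3ccccc3)cc(OCc3ccccc3)cc2O[C@@]1(C(=O)c1ccc(OCc2ccccc2)cc1)Cc1oc(-c2ccc(OCc3ccccc3)cc2)c(OCc2ccccc2)c(=O)c1C(=O)CC(=O)OC | intermediate (precursor of the key step)
21 | (2R)-4,6-bis(benzyloxy)-2-[4-(benzyloxy)benzoyl]-2-{3-(benzyloxy)-2-[4-(benzyloxy)phenyl]-5,7-dihydroxy-4-oxo-4H-chromen-8-yl}-1-benzofuran-3(2H)-one | O=C1c2c(OCc3ccccc3)cc(OCc3ccccc3)cc2O[C@@]1(C(=O)c1ccc(OCc2ccccc2)cc1)c1c(O)cc(O)c2c(=O)c(OCc3ccccc3)c(-c3ccc(OCc4ccccc4)cc3)oc12 | intermediate (not isolated)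
22 | (2S,8'R)-3',4,6-tris(benzyloxy)-2',8'-bis[4-(benzyloxy)phenyl]-5',8'-dihydroxy-3H,4'H,8'H-spiro[[1]benzofuran-2,9'-furo[2,3-h]chromene]-3,4'-dione (pentabenzyl ether of the target; hemiketal OH on the face of the C3 carbonyl) | O=C1c2c(OCc3ccccc3)cc(OCc3ccccc3)cc2O[C@@]12c1c(cc(O)c3c(=O)c(OCc4ccccc4)c(-c4ccc(OCc5ccccc5)cc4)oc13)O[C@]2(O)c1ccc(OCc2ccccc2)cc1 | intermediate (product of the key step)
23 | (2S,8'R)-3',4,5',6,8'-pentahydroxy-2',8'-bis(4-hydroxyphenyl)-3H,4'H,8'H-spiro[[1]benzofuran-2,9'-furo[2,3-h]chromene]-3,4'-dione | O=C1c2c(O)cc(O)cc2O[C@@]12c1c(cc(O)c3c(=O)c(O)c(-c4ccc(O)cc4)oc13)O[C@]2(O)c1ccc(O)cc1 | target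

## Step count and least certain steps

Total: 11 steps. Longest linear sequence: 9 steps (6 → 8 → 11 → 14 → 15 → 16 → 17 → 20 → 22 → 23, steps 3–11). The benzofuranone branch (steps 1–2) joins at step 7.

**Step 10 (key step, proposed new method).**
- What may go wrong: after the first deprotonation the ester is part of a lithium keto ester enolate and is a weak acceptor, so closure may need warming. At that temperature the C8 carbanion has unimolecular exits:
  - β-elimination of the benzofuranone aryloxide (retro-oxa-Michael ring opening), which erases the spiro centre;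
  - 1,2-migration of the aroyl group through a cyclopropanolate.
- The liberated alkoxide can also cleave the 1,3-diketone by retro-Claisen reaction.
- After closure, the hemiketal alkoxide can fragment reversibly to an O7 aryl ester and a planar benzofuranone enolate, which would erode enantiopurity.
- Fallback (known reactions only; sets out from 5, returns at 23): the flavonol is used intact and joined to C2 by lead-mediated arylation of the β-dicarbonyl.
  - Kaempferol F1 is perbenzylated (BnBr, K2CO3, DMF, 80 °C) to 3,5,7-tris(benzyloxy)-2-[4-(benzyloxy)phenyl]-4H-chromen-4-one F2.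
  - F2 is iodinated at C8, the position favoured when O5 is alkylated (N-iodosuccinimide, catalytic CF3CO2H, MeCN), to the 8-iodide F3.
  - Borylation with B2(OH)4, Pd(OAc)2, 2-dicyclohexylphosphino-2',4',6'-triisopropylbiphenyl and KOAc gives the 8-boronic acid F4.
  - Boron–lead exchange with Pb(OAc)4 and catalytic Hg(OAc)2 in CHCl3 gives the aryllead triacetate F5.
  - F5 C-arylates 5 in CHCl3/pyridine at 40–60 °C (Pinhey arylation, which tolerates 2,6-dioxygenated aryl groups and gives quaternary carbons) to the racemic heptabenzyl diketone F6.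
  - The enantiomers are separated by preparative chromatography on a chiral stationary phase to give the (2R) enantiomer F7.
  - Hydrogenolysis (H2, 10% Pd/C, EtOAc/THF) removes seven benzyl groups, and the freed O7 closes the hemiketal to 23.
  - The price is a resolution in place of asymmetric synthesis.

**Step 7.**
- What may go wrong: O-alkylation of the ambident anion, which keeps the benzofuran aromatic, and poor facial selectivity in the ion pair of a weakly basic, strongly delocalized enolate.
- Fallback (from 5 and 15, returns at 16): the alkylation is run without chiral control (Bu4NBr, K2CO3, toluene) to racemic allyl ester F8, and the enantiomers are separated by preparative chromatography on a chiral stationary phase to give 16.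

**Step 5.**
- What may go wrong: O-acylation of the lithium enolate or consumption of the acid chloride by the excess amide base, and loss of the silyl ether during the acid-induced closure followed by lactonization.
- Fallback (from 11, returns at 13 and then 14): the carbon is attached by aldol addition instead of acylation. The lithium enolate of 11 (LiN(SiMe3)2, THF, −78 °C) adds to 4-(benzyloxy)benzaldehyde F9 to give β-hydroxy ketone F10 as a diastereomer mixture. Dess–Martin periodinane (CH2Cl2, 0 °C) oxidizes F10 to diketone 13, which is closed to 14 with AcOH as in the route.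

**Step 9.**
- What may go wrong: slow acyl transfer at a carboxyl group flanked by the pyranone carbonyl and the neopentyl-like side chain, with amine-induced β-elimination at the activated pyranone methylene as a competing process.
- Fallback (from 17, returns at 20): the acid is converted under neutral conditions with 1-chloro-N,N,2-trimethylprop-1-en-1-amine (CH2Cl2, 0 °C) into acid chloride F11. F11 acylates 2,2-dimethyl-1,3-dioxane-4,6-dione (pyridine, CH2Cl2, 0 °C) to the acyl derivative F12. Methanolysis with decarboxylation (MeOH, toluene, 70 °C) gives 20.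

**Step 11.**
- What may go wrong: over-reduction (hydrogenolysis of the benzylic hemiketal C–O bond or reduction of an aryl ketone) or incomplete debenzylation at the hindered O4 of the benzofuranone.
- Fallback (from 22, returns at 23): Lewis-acid debenzylation with BCl3 and pentamethylbenzene as cation scavenger in CH2Cl2 at −78 °C, then aqueous work-up. This avoids reducing conditions altogether.

## Further compounds

F1 | step 10 | kaempferol (3,5,7-trihydroxy-2-(4-hydroxyphenyl)-4H-chromen-4-one) | O=c1c(O)c(-c2ccc(O)cc2)oc2cc(O)cc(O)c12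
F2 | step 10 | 3,5,7-tris(benzyloxy)-2-[4-(benzyloxy)phenyl]-4H-chromen-4-one | O=c1c(OCc2ccccc2)c(-c2ccc(OCc3ccccc3)cc2)oc2cc(OCc3ccccc3)cc(OCc3ccccc3)c12
F3 | step 10 | 3,5,7-tris(benzyloxy)-2-[4-(benzyloxy)phenyl]-8-iodo-4H-chromen-4-one | O=c1c(OCc2ccccc2)c(-c2ccc(OCc3ccccc3)cc2)oc2c(I)c(OCc3ccccc3)cc(OCc3ccccc3)c12
F4 | step 10 | {3,5,7-tris(benzyloxy)-2-[4-(benzyloxy)phenyl]-4-oxo-4H-chromen-8-yl}boronic acid | O=c1c(OCc2ccccc2)c(-c2ccc(OCc3ccccc3)cc2)oc2c(B(O)O)c(OCc3ccccc3)cc(OCc3ccccc3)c12
F5 | step 10 | {3,5,7-tris(benzyloxy)-2-[4-(benzyloxy)phenyl]-4-oxo-4H-chromen-8-yl}lead triacetate | O=c1c(OCc2ccccc2)c(-c2ccc(OCc3ccccc3)cc2)oc2c([Pb](OC(C)=O)(OC(C)=O)OC(C)=O)c(OCc3ccccc3)cc(OCc3ccccc3)c12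
F6 | step 10 | racemic 4,6-bis(benzyloxy)-2-[4-(benzyloxy)benzoyl]-2-{3,5,7-tris(benzyloxy)-2-[4-(benzyloxy)phenyl]-4-oxo-4H-chromen-8-yl}-1-benzofuran-3(2H)-one | O=C1c2c(OCc3ccccc3)cc(OCc3ccccc3)cc2OC1(C(=O)c1ccc(OCc2ccccc2)cc1)c1c(OCc2ccccc2)cc(OCc2ccccc2)c2c(=O)c(OCc3ccccc3)c(-c3ccc(OCc4ccccc4)cc3)oc12
F7 | step 10 | (2R)-4,6-bis(benzyloxy)-2-[4-(benzyloxy)benzoyl]-2-{3,5,7-tris(benzyloxy)-2-[4-(benzyloxy)phenyl]-4-oxo-4H-chromen-8-yl}-1-benzofuran-3(2H)-one | O=C1c2c(OCc3ccccc3)cc(OCc3ccccc3)cc2O[C@@]1(C(=O)c1ccc(OCc2ccccc2)cc1)c1c(OCc2ccccc2)cc(OCc2ccccc2)c2c(=O)c(OCc3ccccc3)c(-c3ccc(OCc4ccccc4)cc3)oc12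
F8 | step 7 | racemic prop-2-en-1-yl 5-(benzyloxy)-6-[4-(benzyloxy)phenyl]-2-({4,6-bis(benzyloxy)-2-[4-(benzyloxy)benzoyl]-3-oxo-2,3-dihydro-1-benzofuran-2-yl}methyl)-4-oxo-4H-pyran-3-carboxylate | O=C1c2c(OCc3ccccc3)cc(OCc3ccccc3)cc2OC1(C(=O)c1ccc(OCc2ccccc2)cc1)Cc1oc(-c2ccc(OCc3ccccc3)cc2)c(OCc2ccccc2)c(=O)c1C(=O)OCC=C
F9 | step 5 | 4-(benzyloxy)benzaldehyde | O=Cc1ccc(OCc2ccccc2)cc1
F10 | step 5 | prop-2-en-1-yl 2-{2-(benzyloxy)-3-[4-(benzyloxy)phenyl]-3-hydroxypropanoyl}-4-[(tert-butyldimethylsilyl)oxy]-3-(pyrrolidin-1-yl)but-2-enoate (diastereomer mixture) | C=CCOC(=O)C(C(=O)C(OCc1ccccc1)C(O)c1ccc(OCc2ccccc2)cc1)=C(CO[Si](C)(C)C(C)(C)C)N1CCCC1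
F11 | step 9 | 5-(benzyloxy)-6-[4-(benzyloxy)phenyl]-2-({(2R)-4,6-bis(benzyloxy)-2-[4-(benzyloxy)benzoyl]-3-oxo-2,3-dihydro-1-benzofuran-2-yl}methyl)-4-oxo-4H-pyran-3-carbonyl chloride | O=C1c2c(OCc3ccccc3)cc(OCc3ccccc3)cc2O[C@@]1(C(=O)c1ccc(OCc2ccccc2)cc1)Cc1oc(-c2ccc(OCc3ccccc3)cc2)c(OCc2ccccc2)c(=O)c1C(Cl)=O
F12 | step 9 | 5-{[5-(benzyloxy)-6-[4-(benzyloxy)phenyl]-2-({(2R)-4,6-bis(benzyloxy)-2-[4-(benzyloxy)benzoyl]-3-oxo-2,3-dihydro-1-benzofuran-2-yl}methyl)-4-oxo-4H-pyran-3-yl](hydroxy)methylidene}-2,2-dimethyl-1,3-dioxane-4,6-dione | O=C1c2c(OCc3ccccc3)cc(OCc3ccccc3)cc2O[C@@]1(C(=O)c1ccc(OCc2ccccc2)cc1)Cc1oc(-c2ccc(OCc3ccccc3)cc2)c(OCc2ccccc2)c(=O)c1C(O)=C1C(=O)OC(C)(C)OC1=O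
F0 | step 11 | none | none
A1 | alternative 1 | di-tert-butyl 2-[3,5-bis(benzyloxy)phenoxy]-2-{3,5-bis(benzyloxy)-2-[4-(benzyloxy)phenyl]-7-hydroxy-4-oxo-4H-chromen-8-yl}propanedioate | CC(C)(C)OC(=O)C(Oc1cc(OCc2ccccc2)cc(OCc2ccccc2)c1)(C(=O)OC(C)(C)C)c1c(O)cc(OCc2ccccc2)c2c(=O)c(OCc3ccccc3)c(-c3ccc(OCc4ccccc4)cc3)oc12
A2 | alternative 1 | tert-butyl 3-[3,5-bis(benzyloxy)phenoxy]-2-oxo-2,3-dihydrofuro[2,3-h]chromen-6-one-3-carboxylate lactone carrying 4-benzyloxy (flavonol O5), 7-benzyloxy (flavonol O3) and the 4-(benzyloxy)phenyl group | O=C1Oc2cc(OCc5ccccc5)c3c(=O)c(OCc5ccccc5)c(-c4ccc(OCc5ccccc5)cc4)oc3c2[C@]1(Oc1cc(OCc5ccccc5)cc(OCc5ccccc5)c1)C(=O)OC(C)(C)C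
A3 | alternative 2 | spiro 5-(diazoacetyl)furan-3(2H)-one joined at C2 to the methyl ketal of the tetrabenzylated flavonol hemiketal unit | O=C1C=C(C(=O)C=[N+]=[N-])O[C@@]12c1c(cc(OCc3ccccc3)c3c(=O)c(OCc4ccccc4)c(-c4ccc(OCc5ccccc5)cc4)oc13)O[C@]2(OC)c1ccc(OCc2ccccc2)cc1
A4 | alternative 2 | benzyl ethynyl ether | C#COCc1ccccc1
A5 | alternative 2 | pentabenzyl methyl ketal of the target with free 4-OH on the benzofuranone | O=C1c2c(O)cc(OCc5ccccc5)cc2O[C@@]12c1c(cc(OCc5ccccc5)c3c(=O)c(OCc5ccccc5)c(-c4ccc(OCc5ccccc5)cc4)oc13)O[C@]2(OC)c1ccc(OCc5ccccc5)cc1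
A6 | alternative 3 | racemic 8-[4,6-bis(benzyloxy)-3-oxo-2,3-dihydro-1-benzofuran-2-yl]-3,5-bis(benzyloxy)-2-[4-(benzyloxy)phenyl]-4-oxo-4H-chromen-7-yl 4-(benzyloxy)benzoate | O=C1c2c(OCc3ccccc3)cc(OCc3ccccc3)cc2OC1c1c(OC(=O)c2ccc(OCc3ccccc3)cc2)cc(OCc2ccccc2)c2c(=O)c(OCc3ccccc3)c(-c3ccc(OCc4ccccc4)cc3)oc12
A7 | alternative 3 | hexabenzyl ether of the target (free hemiketal OH) | O=C1c2c(OCc5ccccc5)cc(OCc5ccccc5)cc2O[C@@]12c1c(cc(OCc5ccccc5)c3c(=O)c(OCc5ccccc5)c(-c4ccc(OCc5ccccc5)cc4)oc13)O[C@]2(O)c1ccc(OCc5ccccc5)cc1
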